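**Retrosynthetic overview**

1. The exocyclic alkene of the target is 5E (side chain syn to C4–OH, the less stable isomer), so it is set last by photo-isomerisation of the 5Z tetronic acid, which comes from aldol/elimination/O-demethylation of a C20 aldehyde with 3-methyltetronic acid methyl ether.
2. The aldehyde comes from a primary alcohol whose skipped (E,E)-diene is cut at C11–C12: Pd-catalysed coupling of an (E)-alkenylalane (Zr-catalysed methylalumination of a chiral alkynol) with an (E)-allylic chloride.
3. The allylic chloride comes from 3-(pent-4-ynyl)furan by methylalumination, hydroxymethylation and chlorination.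
4. Key step: the furan ring is built by [4+2] cycloaddition of 4-phenyloxazole to one alkyne of hepta-1,6-diyne, followed by retro-[4+2] loss of benzonitrile.
5. The only stereocentre (C18) is bought as (R)-3-bromo-2-methylpropan-1-ol. Ring order: furan formed first (step 1); the butenolide ring is bought and attached at the end.

Atom labels (variabilin-type): furan C1–C4, chain C5–C20 (stereocentre C18, exocyclic CH = C20), butenolide C21–C24.

Assumption: 4-phenyloxazole, 3-methyltetronic acid and (R)-3-bromo-2-methylpropan-1-ol are taken as catalogue compounds.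

**Route**

Step 1
Reactants: 1 hepta-1,6-diyne; 2 4-phenyl-1,3-oxazole
Product: 4 3-(pent-4-yn-1-yl)furan, via oxazole–alkyne cycloadduct 3 (not isolated)
Conditions: 1 (6 equiv), 2 (1 equiv), hydroquinone (cat.), neat, sealed tube, 200 °C, 24 h; distil off and recycle excess 1; SiO2
Reagents that add atoms: none
Why: The oxazole acts as an azadiene in a thermal Diels–Alder [4+2] cycloaddition with one terminal alkyne (excess diyne suppresses bis-addition), and adduct 3 loses benzonitrile by retro-Diels–Alder to give the aromatic 3-alkylfuran, whichever way round the alkyne adds.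

Step 2
Reactants: 4 3-(pent-4-yn-1-yl)furan
Product: 7 (2E)-6-(furan-3-yl)-3-methylhex-2-en-1-ol, via alkenyldimethylalane 5 (not isolated), via lithium alkenylalanate 6 (not isolated)
Conditions: Me3Al (2 equiv), Cp2ZrCl2 (0.2 equiv), CH2Cl2, 0 °C to rt; evaporate; n-BuLi (1 equiv), hexane/THF, −78 to 0 °C; (CH2O)n, rt; cold 1 M HCl
Reagents that add atoms: trimethylaluminium, C[Al](C)C; paraformaldehyde (CH2O unit), C=O
Why: Negishi Zr-catalysed carboalumination adds Me and Al syn with Al at the terminus, so the trisubstituted alkene is E, and the alanate is hydroxymethylated with retention.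

Step 3
Reactants: 7 (2E)-6-(furan-3-yl)-3-methylhex-2-en-1-ol
Product: 9 3-[(4E)-6-chloro-4-methylhex-4-en-1-yl]furan, via allylic mesylate 8 (not isolated)
Conditions: MsCl, 2,4,6-collidine, LiCl, DMF, 0 °C
Reagents that add atoms: lithium chloride, [Li+].[Cl-]
Why: Collington–Meyers chlorination displaces the in-situ mesylate by chloride (SN2) without allylic transposition or loss of E geometry, under non-acidic conditions that spare the furan.

Step 4
Reactants: 10 (2R)-3-bromo-2-methylpropan-1-ol; 11 (4-bromobut-1-yn-1-yl)trimethylsilane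
Product: 14 (2S)-2-methyl-7-(trimethylsilyl)hept-6-yn-1-ol, via magnesium alkoxide 12 (not isolated), via homopropargyl Grignard reagent 13 (not isolated)
Conditions: 10, i-PrMgCl (1.0 equiv), THF, −30 °C; 13 (from 11, Mg, THF; 1.5 equiv), Li2CuCl4 (5 mol%), −30 to 0 °C; aq. NH4Cl
Reagents that add atoms: none
Why: Kochi Cu-catalysed sp3–sp3 Grignard cross-coupling at the primary bromide, with the hydroxyl masked in situ as its magnesium alkoxide; the stereocentre is not touched and only its CIP descriptor changes from R to S.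

Step 5
Reactants: 14 (2S)-2-methyl-7-(trimethylsilyl)hept-6-yn-1-ol
Product: 15 (2S)-2-methylhept-6-yn-1-ol
Conditions: K2CO3 (0.2 equiv), MeOH, rt
Reagents that add atoms: none
Why: Base-catalysed methanolysis of the alkynyl C–Si bond (protodesilylation) frees the terminal alkyne and nothing else reacts.

Step 6
Reactants: 15 (2S)-2-methylhept-6-yn-1-ol; 9 3-[(4E)-6-chloro-4-methylhex-4-en-1-yl]furan
Product: 17 (2S,6E,9E)-13-(furan-3-yl)-2,6,10-trimethyltrideca-6,9-dien-1-ol, via alkenylalane aluminium alkoxide 16 (not isolated)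
Conditions: 15, Me3Al (3 equiv), Cp2ZrCl2 (0.25 equiv), ClCH2CH2Cl, 0 °C to rt; then 9, Pd(PPh3)4 (5 mol%), THF, rt; cold 1 M HCl
Reagents that add atoms: trimethylaluminium, C[Al](C)C
Why: Negishi carboalumination (hydroxyl carried as its aluminium alkoxide) gives the (E)-alkenylalane by syn addition, and Pd(0)-catalysed alkenyl–allyl cross-coupling joins it to the primary allylic carbon of 9 with retention of both alkene geometries, giving the (E,E)-1,4-diene.

Step 7
Reactants: 17 (2S,6E,9E)-13-(furan-3-yl)-2,6,10-trimethyltrideca-6,9-dien-1-ol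
Product: 18 (2S,6E,9E)-13-(furan-3-yl)-2,6,10-trimethyltrideca-6,9-dienal
Conditions: Dess–Martin periodinane, CH2Cl2, 0 °C to rt; Na2S2O3/NaHCO3 work-up; used at once
Reagents that add atoms: none
Why: Dess–Martin oxidation is a neutral, non-epimerising oxidation of the primary alcohol to the α-branched aldehyde and leaves furan and alkenes alone.

Step 8
Reactants: 19 4-hydroxy-3-methylfuran-2(5H)-one (3-methyltetronic acid)
Product: 20 4-methoxy-3-methylfuran-2(5H)-one
Conditions: Me2SO4, K2CO3, acetone, reflux
Reagents that add atoms: dimethyl sulfate, COS(=O)(=O)OC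
Why: O-alkylation of the vinylogous acid gives the 4-methoxy tetronate, which masks the acidic OH so that C5 can be lithiated.

Step 9
Reactants: 20 4-methoxy-3-methylfuran-2(5H)-one; 18 (2S,6E,9E)-13-(furan-3-yl)-2,6,10-trimethyltrideca-6,9-dienal
Product: 22 5-[(2S,6E,9E)-13-(furan-3-yl)-1-hydroxy-2,6,10-trimethyltrideca-6,9-dien-1-yl]-4-methoxy-3-methylfuran-2(5H)-one (diastereomer mixture at C5 and C1'), via lithiated tetronate 21 (not isolated)
Conditions: LDA (1.2 equiv), THF, −78 °C; then 18, −78 °C; aq. NH4Cl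
Reagents that add atoms: none
Why: γ-Deprotonation at C5 gives the lithium dienolate, which adds to the aldehyde in an aldol reaction at −78 °C without epimerising C18; the two new stereocentres are uncontrolled and are both removed in step 10.

Step 10
Reactants: 22 aldol adduct
Product: 24 (5Z)-5-[(2S,6E,9E)-13-(furan-3-yl)-2,6,10-trimethyltrideca-6,9-dien-1-ylidene]-4-methoxy-3-methylfuran-2(5H)-one, via secondary mesylate 23 (not isolated)
Conditions: MsCl, Et3N, CH2Cl2, 0 °C; then DBU, rt
Reagents that add atoms: none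
Why: Mesylation then DBU-induced E1cB elimination through the extended dienolate gives the conjugated 5-ylidene tetronate, mainly the thermodynamically preferred Z isomer (chain syn to the ring oxygen); any E isomer is carried on because step 12 re-sets this alkene.

Step 11
Reactants: 24 (5Z)-ylidene methyl tetronate
Product: 25 (5Z)-5-[(2S,6E,9E)-13-(furan-3-yl)-2,6,10-trimethyltrideca-6,9-dien-1-ylidene]-4-hydroxy-3-methylfuran-2(5H)-one
Conditions: NaSEt (3 equiv), DMF, 50 °C; cold 1 M HCl to pH 3
Reagents that add atoms: none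
Why: SN2 O-demethylation of the vinylogous methyl ester by thiolate frees the tetronic acid without strong acid, so furan, skipped diene and C18 are untouched.

Step 12
Reactants: 25 (5Z)-tetronic acid
Product: 26 (5E)-5-[(2S,6E,9E)-13-(furan-3-yl)-2,6,10-trimethyltrideca-6,9-dien-1-ylidene]-4-hydroxy-3-methylfuran-2(5H)-one (target)
Conditions: hν (300 nm), degassed MeCN, 10 °C, to the photostationary state; reversed-phase HPLC in the dark; recovered 25 re-irradiated
Reagents that add atoms: none
Why: Direct excitation of the ylidene-tetronic acid chromophore (the only absorber above 280 nm) causes photochemical Z/E isomerisation of the exocyclic alkene, and the 5E isomer is separated from the mixture; C18 and the two trisubstituted alkenes are not involved.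

**Compound list**

1 | hepta-1,6-diyne | C#CCCCC#C | starting material
2 | 4-phenyl-1,3-oxazole | c1ccc(cc1)-c1cocn1 | starting material
3 | 6-(pent-4-yn-1-yl)-3-phenyl-7-oxa-2-azabicyclo[2.2.1]hepta-2,5-diene (racemic; one regioisomer drawn) | C#CCCCC1=CC2OC1N=C2c1ccccc1 | intermediate
4 | 3-(pent-4-yn-1-yl)furan | C#CCCCc1ccoc1 | intermediate
5 | [(1E)-5-(furan-3-yl)-2-methylpent-1-en-1-yl]dimethylalane | C[Al](C)/C=C(\C)CCCc1ccoc1 | intermediate
6 | lithium butyl[(1E)-5-(furan-3-yl)-2-methylpent-1-en-1-yl]dimethylaluminate | [Li+].CCCC[Al-](C)(C)/C=C(\C)CCCc1ccoc1 | intermediate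
7 | (2E)-6-(furan-3-yl)-3-methylhex-2-en-1-ol | OC/C=C(\C)CCCc1ccoc1 | intermediate
8 | (2E)-6-(furan-3-yl)-3-methylhex-2-en-1-yl methanesulfonate | CS(=O)(=O)OC/C=C(\C)CCCc1ccoc1 | intermediate
9 | 3-[(4E)-6-chloro-4-methylhex-4-en-1-yl]furan | ClC/C=C(\C)CCCc1ccoc1 | intermediate
10 | (2R)-3-bromo-2-methylpropan-1-ol | OC[C@@H](C)CBr | starting material
11 | (4-bromobut-1-yn-1-yl)trimethylsilane | C[Si](C)(C)C#CCCBr | starting material
12 | chloromagnesium (2R)-3-bromo-2-methylpropan-1-olate | Cl[Mg]OC[C@@H](C)CBr | intermediate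
13 | [4-(trimethylsilyl)but-3-yn-1-yl]magnesium bromide | C[Si](C)(C)C#CCC[Mg]Br | intermediate
14 | (2S)-2-methyl-7-(trimethylsilyl)hept-6-yn-1-ol | OC[C@@H](C)CCCC#C[Si](C)(C)C | intermediate
15 | (2S)-2-methylhept-6-yn-1-ol | OC[C@@H](C)CCCC#C | intermediate
16 | dimethylaluminium (2S,6E)-7-(dimethylalumanyl)-2,6-dimethylhept-6-en-1-olate | C[Al](C)OC[C@@H](C)CCC/C(C)=C/[Al](C)C | intermediate
17 | (2S,6E,9E)-13-(furan-3-yl)-2,6,10-trimethyltrideca-6,9-dien-1-ol | OC[C@@H](C)CCC/C(C)=C/C/C=C(\C)CCCc1ccoc1 | intermediate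
18 | (2S,6E,9E)-13-(furan-3-yl)-2,6,10-trimethyltrideca-6,9-dienal | O=C[C@@H](C)CCC/C(C)=C/C/C=C(\C)CCCc1ccoc1 | intermediate
19 | 4-hydroxy-3-methylfuran-2(5H)-one (3-methyltetronic acid) | CC1=C(O)COC1=O | starting material
20 | 4-methoxy-3-methylfuran-2(5H)-one | COC1=C(C)C(=O)OC1 | intermediate
21 | 5-lithio-4-methoxy-3-methylfuran-2(5H)-one (lithium dienolate) | COC1=C(C)C(=O)OC1[Li] | intermediate
22 | 5-[(2S,6E,9E)-13-(furan-3-yl)-1-hydroxy-2,6,10-trimethyltrideca-6,9-dien-1-yl]-4-methoxy-3-methylfuran-2(5H)-one (mixture at C5 and C1') | COC1=C(C)C(=O)OC1C(O)[C@@H](C)CCC/C(C)=C/C/C=C(\C)CCCc1ccoc1 | intermediate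
23 | (2S,6E,9E)-13-(furan-3-yl)-1-(3-methoxy-4-methyl-5-oxo-2,5-dihydrofuran-2-yl)-2,6,10-trimethyltrideca-6,9-dien-1-yl methanesulfonate (mixture) | COC1=C(C)C(=O)OC1C(OS(C)(=O)=O)[C@@H](C)CCC/C(C)=C/C/C=C(\C)CCCc1ccoc1 | intermediate
24 | (5Z)-5-[(2S,6E,9E)-13-(furan-3-yl)-2,6,10-trimethyltrideca-6,9-dien-1-ylidene]-4-methoxy-3-methylfuran-2(5H)-one | COC1=C(C)C(=O)O/C1=C\[C@@H](C)CCC/C(C)=C/C/C=C(\C)CCCc1ccoc1 | intermediate
25 | (5Z)-5-[(2S,6E,9E)-13-(furan-3-yl)-2,6,10-trimethyltrideca-6,9-dien-1-ylidene]-4-hydroxy-3-methylfuran-2(5H)-one | CC1=C(O)/C(=C/[C@@H](C)CCC/C(C)=C/C/C=C(\C)CCCc2ccoc2)OC1=O | intermediate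
26 | (5E)-5-[(2S,6E,9E)-13-(furan-3-yl)-2,6,10-trimethyltrideca-6,9-dien-1-ylidene]-4-hydroxy-3-methylfuran-2(5H)-one | CC1=C(O)/C(=C\[C@@H](C)CCC/C(C)=C/C/C=C(\C)CCCc2ccoc2)OC1=O | target

**Step count and risks**

Total: 12 steps. Longest linear sequence: 9 steps (1, 2, 3, 6, 7, 9, 10, 11, 12).

The three steps most likely to fail are steps 1, 9 and 12.

Step 1 may fail because an unactivated alkyne needs about 200 °C to react with the oxazole, and the diyne can oligomerise or add twice. The fallback buys the furan instead of building it. It sets out from Grignard reagent 13 (made from 11 as in step 4), which is coupled with commercial 3-(bromomethyl)furan under Li2CuCl4 catalysis in THF at −20 °C to give trimethyl[5-(furan-3-yl)pent-1-yn-1-yl]silane F1. K2CO3 in MeOH then removes the silyl group, and the route is rejoined at 4.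

Step 9 may fail because the basic dienolate can enolise the α-branched aldehyde (epimerising C18) or the adduct can undergo retro-aldol. The fallback replaces aldol/elimination by an olefination. It sets out from 20, which is brominated at C5 (NBS, AIBN, CCl4 or PhCF3, reflux) to 5-bromo-4-methoxy-3-methylfuran-2(5H)-one F2. Arbuzov reaction with triethyl phosphite gives diethyl (3-methoxy-4-methyl-5-oxo-2,5-dihydrofuran-2-yl)phosphonate F3. Horner–Wadsworth–Emmons reaction of F3 (NaH, THF, 0 °C) with aldehyde 18 gives the ylidene tetronate directly, and the route is rejoined at 24, skipping 22 and 23.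

Step 12 may fail if the photostationary mixture is poor in the 5E isomer or the isomers cannot be separated. The fallback sets the 5E geometry before the ring is closed. Commercial methyl bis(2,2,2-trifluoroethyl)phosphonoacetate is converted by diazo transfer (p-ABSA, DBU, MeCN) into methyl 2-[bis(2,2,2-trifluoroethoxy)phosphoryl]-2-diazoacetate F4. Rh2(OAc)4-catalysed O–H insertion into propanoic acid gives methyl 2-[bis(2,2,2-trifluoroethoxy)phosphoryl]-2-(propanoyloxy)acetate F5. The fallback then sets out from aldehyde 18: Still–Gennari-type olefination with F5 (KHMDS, 18-crown-6, THF, −78 °C) should, under kinetic control and by analogy with other α-substituted Still–Gennari reagents, place the chain cis to the ester, giving methyl (2E,4S,8E,11E)-15-(furan-3-yl)-4,8,12-trimethyl-2-(propanoyloxy)pentadeca-2,8,11-trienoate F6. Dieckmann cyclisation of the propanoate enolate onto the methyl ester (LiHMDS, THF, −78 to −20 °C; cold dilute acid) closes the tetronic acid with the enol-ester geometry retained, and the route is rejoined at 26.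

**Further compounds**

F1 | step 1 | trimethyl[5-(furan-3-yl)pent-1-yn-1-yl]silane | C[Si](C)(C)C#CCCCc1ccoc1
F2 | step 9 | 5-bromo-4-methoxy-3-methylfuran-2(5H)-one | COC1=C(C)C(=O)OC1Br
F3 | step 9 | diethyl (3-methoxy-4-methyl-5-oxo-2,5-dihydrofuran-2-yl)phosphonate | CCOP(=O)(OCC)C1OC(=O)C(C)=C1OC
F4 | step 12 | methyl 2-[bis(2,2,2-trifluoroethoxy)phosphoryl]-2-diazoacetate | COC(=O)C(=[N+]=[N-])P(=O)(OCC(F)(F)F)OCC(F)(F)F
F5 | step 12 | methyl 2-[bis(2,2,2-trifluoroethoxy)phosphoryl]-2-(propanoyloxy)acetate | CCC(=O)OC(C(=O)OC)P(=O)(OCC(F)(F)F)OCC(F)(F)F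
F6 | step 12 | methyl (2E,4S,8E,11E)-15-(furan-3-yl)-4,8,12-trimethyl-2-(propanoyloxy)pentadeca-2,8,11-trienoate | CCC(=O)O/C(C(=O)OC)=C/[C@@H](C)CCC/C(C)=C/C/C=C(\C)CCCc1ccoc1
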